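The cycloheptenone ring is cut by a (4+3) disconnection: its α-carboxy enone carbons C5=C4–C3a (azulene numbering) become a rhodium vinylcarbenoid and C6–C7–C8–C8a a 1,3-diene. One tandem cyclopropanation/Cope step joins C5 to C6 and C3a to C8a, creating the seven-membered ring, the quaternary methyl-bearing C8a and the trans C3a–H/C8a–CH3 relationship. Its precursors are acyclic: an (E)-vinyldiazoacetate with a masked acetonyl arm on C3a and a (Z)-diene with a siloxyethyl arm on C8a. These arms are later joined by aldol condensation into the cyclopentane, and the C6 oxygen then anchors a radical cyclisation that sets C7 and C8.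

Key step: step 7

Assumption: one enantiomer of Rh2(BTPCP)4 exposes the carbenoid face leading to cyclopropane 10 as drawn; that enantiomer is identified by trial.

Step 1
Reactants: 1 4-methyl-5,6-dihydro-2H-pyran-2-one
Product: 2 4-methyl-5,6-dihydro-2H-pyran-2-ol
Conditions: i-Bu2AlH (1.1 equiv), CH2Cl2, −78 °C; aq. potassium sodium tartrate
Reagents that add atoms: none
Why: Partial reduction of a lactone at low temperature stops at the tetrahedral aluminium hemiacetal, so the unsaturated lactol should result without ring opening or 1,4-reduction.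

Step 2
Reactants: 2 4-methyl-5,6-dihydro-2H-pyran-2-ol
Product: 3 (3Z)-3-methylhexa-3,5-dien-1-ol
Conditions: Ph3PCH3Br (2.5 equiv), KOt-Bu (2.4 equiv), THF, 0 to 23 °C
Reagents that add atoms: methyltriphenylphosphonium bromide C[P+](c1ccccc1)(c1ccccc1)c1ccccc1.[Br-]
Why: Wittig methylenation of the open hydroxy-enal tautomer of the lactol should give the diene, the Z geometry of the trisubstituted alkene having been fixed by the ring before it opens.

Step 3
Reactants: 3 (3Z)-3-methylhexa-3,5-dien-1-ol
Product: 4 tert-butyl(dimethyl){[(3Z)-3-methylhexa-3,5-dien-1-yl]oxy}silane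
Conditions: t-BuMe2SiCl, imidazole, CH2Cl2, 23 °C
Reagents that add atoms: tert-butyldimethylsilyl chloride CC(C)(C)[Si](C)(C)Cl
Why: Imidazole-promoted silylation of the primary alcohol removes the O–H bond that would otherwise insert into the rhodium carbenoid of step 7.

Step 4
Reactants: 5 ethyl 3-(2-methyl-1,3-dioxolan-2-yl)propanoate
Product: 6 3-(2-methyl-1,3-dioxolan-2-yl)propanal
Conditions: i-Bu2AlH (1.05 equiv), CH2Cl2, −78 °C
Reagents that add atoms: none
Why: Partial ester reduction at −78 °C stops at the aluminium acetal and should release the aldehyde on work-up.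

Step 5
Reactants: 6 3-(2-methyl-1,3-dioxolan-2-yl)propanal; 7 tert-butyl diazoacetate
Product: 8 tert-butyl 2-diazo-3-hydroxy-5-(2-methyl-1,3-dioxolan-2-yl)pentanoate
Conditions: DBU (0.1 equiv), MeCN, 23 °C
Reagents that add atoms: none
Why: Base-catalysed aldol-type addition of the diazoacetate carbanion to an aldehyde gives the β-hydroxy-α-diazo ester without loss of nitrogen.

Step 6
Reactants: 8 tert-butyl 2-diazo-3-hydroxy-5-(2-methyl-1,3-dioxolan-2-yl)pentanoate
Product: 9 tert-butyl (3E)-2-diazo-5-(2-methyl-1,3-dioxolan-2-yl)pent-3-enoate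
Conditions: POCl3 (1.5 equiv), Et3N (4 equiv), CH2Cl2, 0 to 23 °C
Reagents that add atoms: none
Why: Dehydration through the dichlorophosphate (base-induced β-elimination) gives the conjugated vinyldiazoacetate, the E alkene being favoured on steric grounds.

Step 7
Reactants: 4 tert-butyl(dimethyl){[(3Z)-3-methylhexa-3,5-dien-1-yl]oxy}silane; 9 tert-butyl (3E)-2-diazo-5-(2-methyl-1,3-dioxolan-2-yl)pent-3-enoate
Product: 11 tert-butyl (3R,4R)-4-[2-(tert-butyldimethylsilyloxy)ethyl]-4-methyl-3-[(2-methyl-1,3-dioxolan-2-yl)methyl]cyclohepta-1,5-diene-1-carboxylate, via cis-divinylcyclopropane 10 (not isolated)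
Conditions: Rh2(BTPCP)4 (1 mol %; catalyst enantiomer chosen to give (1S,2S)-10; BTPCP = 1-(4-bromophenyl)-2,2-diphenylcyclopropane-1-carboxylate), 4 (3 equiv), CH2Cl2, 23 °C, slow addition of 9; then PhMe, 80 °C
Reagents that add atoms: none
Why: The dirhodium tetracarboxylate turns 9 into an electrophilic donor/acceptor vinylcarbenoid that cyclopropanates the unhindered terminal vinyl group of 4 in a concerted, asynchronous [2+1] addition with the two alkenyl groups cis (10); 10 then undergoes a boat-like [3,3] divinylcyclopropane Cope shift that makes the C3a–C8a bond as the cyclopropane bond opens, so that the net (4+3) cycloaddition also delivers the C5–C6 bond. The closest known reaction type is the rhodium-catalysed tandem cyclopropanation/Cope rearrangement of vinyldiazoacetates with dienes, including cases that create a quaternary centre at the diene terminus. The three-membered ring is closed by [2+1] addition and the seven-membered ring by ring expansion through the sigmatropic shift, not by an end-to-end cyclisation. The absolute configuration of both new stereocentres follows from the carbenoid face exposed by the chiral catalyst, and their relative configuration from the boat transition state, which places the two outward (E) substituents, the dioxolanylmethyl arm on C3a and the methyl group on C8a, cis and the inward siloxyethyl chain trans to that arm. The step needs chemoselectivity for the monosubstituted alkene over the trisubstituted alkene and the allylic and α-oxy C–H bonds, cis-selective cyclopropanation and a stereospecific Cope shift; the steric demand of the donor/acceptor carbenoid, the excess of diene and the fixed E and Z alkene geometries secure these.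

Step 8
Reactants: 11 tert-butyl (3R,4R)-4-[2-(tert-butyldimethylsilyloxy)ethyl]-4-methyl-3-[(2-methyl-1,3-dioxolan-2-yl)methyl]cyclohepta-1,5-diene-1-carboxylate
Product: 12 tert-butyl (3R,4R)-4-(2-hydroxyethyl)-4-methyl-3-(2-oxopropyl)cyclohepta-1,5-diene-1-carboxylate
Conditions: 1 M HCl, THF, 23 °C
Reagents that add atoms: water O
Why: Aqueous acid hydrolyses the dioxolane and the silyl ether in one operation, while the tert-butyl ester, which needs strong anhydrous acid, should survive (acetal hydrolysis and desilylation).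

Step 9
Reactants: 12 tert-butyl (3R,4R)-4-(2-hydroxyethyl)-4-methyl-3-(2-oxopropyl)cyclohepta-1,5-diene-1-carboxylate
Product: 13 tert-butyl (3R,4R)-4-methyl-4-(2-oxoethyl)-3-(2-oxopropyl)cyclohepta-1,5-diene-1-carboxylate
Conditions: Dess–Martin periodinane (1.3 equiv), NaHCO3, CH2Cl2, 0 to 23 °C
Reagents that add atoms: none
Why: Dess–Martin oxidation converts the primary alcohol into the aldehyde under buffered conditions that leave the ketone, the ester and the skipped diene untouched.

Step 10
Reactants: 13 tert-butyl (3R,4R)-4-methyl-4-(2-oxoethyl)-3-(2-oxopropyl)cyclohepta-1,5-diene-1-carboxylate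
Product: 15 tert-butyl (3aR,8aR)-3-acetyl-8a-methyl-1,3a,6,8a-tetrahydroazulene-5-carboxylate, via aldol adduct 14 (not isolated)
Conditions: KOH (0.3 equiv), MeOH, 0 °C
Reagents that add atoms: none
Why: In this intramolecular aldol condensation the more substituted ketone enolate adds 5-exo-trig to the aldehyde, whose own α-carbon is neopentylic, and aldol 14 loses water to the conjugated 1-acetylcyclopentene; the trans ring fusion is already fixed by C3a and C8a.

Step 11
Reactants: 15 tert-butyl (3aR,8aR)-3-acetyl-8a-methyl-1,3a,6,8a-tetrahydroazulene-5-carboxylate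
Product: 16 tert-butyl (3S,3aS,8aR)-3-acetyl-8a-methyl-1,2,3,3a,6,8a-hexahydroazulene-5-carboxylate
Conditions: [(Ph3P)CuH]6 (0.4 equiv), H2O (2 equiv), PhMe, 23 °C
Reagents that add atoms: none
Why: Copper hydride adds 1,4 to the enone only, the hindered tert-butyl enoate and the isolated alkene being much less reactive, and the enolate is protonated at C3 from the face opposite the angular methyl group, which places the acetyl group cis to that methyl (conjugate reduction with kinetic protonation).

Step 12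
Reactants: 16 tert-butyl (3S,3aS,8aR)-3-acetyl-8a-methyl-1,2,3,3a,6,8a-hexahydroazulene-5-carboxylate
Product: 17 tert-butyl (3S,3aS,8aR)-3-(2-hydroxypropan-2-yl)-8a-methyl-1,2,3,3a,6,8a-hexahydroazulene-5-carboxylate
Conditions: CeCl3 (3 equiv), MeLi (3 equiv), THF, −78 °C; aq. NH4Cl
Reagents that add atoms: methyllithium [Li]C
Why: The weakly basic organocerium reagent adds 1,2 to the methyl ketone without enolising it, so the C3 configuration is kept, and the tert-butyl enoate is inert at −78 °C.

Step 13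
Reactants: 17 tert-butyl (3S,3aS,8aR)-3-(2-hydroxypropan-2-yl)-8a-methyl-1,2,3,3a,6,8a-hexahydroazulene-5-carboxylate
Product: 18 tert-butyl (3S,3aS,6S,8aR)-6-hydroxy-3-(2-hydroxypropan-2-yl)-8a-methyl-1,2,3,3a,6,8a-hexahydroazulene-5-carboxylate
Conditions: SeO2 (0.5 equiv), t-BuOOH (2 equiv), CH2Cl2, 23 °C
Reagents that add atoms: selenium dioxide O=[Se]=O; tert-butyl hydroperoxide CC(C)(C)OO
Why: SeO2 attacks the only electron-rich alkene (C7=C8) by an ene reaction followed by a [2,3]-sigmatropic shift at its single allylic position C6; approach to the face opposite the C8a methyl group and suprafacial oxygen delivery should give the 6S alcohol.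

Step 14
Reactants: 18 tert-butyl (3S,3aS,6S,8aR)-6-hydroxy-3-(2-hydroxypropan-2-yl)-8a-methyl-1,2,3,3a,6,8a-hexahydroazulene-5-carboxylate
Product: 19 tert-butyl (3S,3aS,6S,8aR)-6-[(1-bromo-2-methoxypropan-2-yl)oxy]-3-(2-hydroxypropan-2-yl)-8a-methyl-1,2,3,3a,6,8a-hexahydroazulene-5-carboxylate
Conditions: 2-methoxypropene (3 equiv), N-bromosuccinimide (1.2 equiv), CH2Cl2, −78 to −30 °C
Reagents that add atoms: 2-methoxypropene COC(C)=C; N-bromosuccinimide O=C1CCC(=O)N1Br
Why: In this bromoketalisation the bromonium/oxocarbenium ion from the enol ether is captured by the less hindered secondary allylic hydroxyl, the tertiary carbinol being too hindered to compete at low temperature.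

Step 15
Reactants: 19 tert-butyl (3S,3aS,6S,8aR)-6-[(1-bromo-2-methoxypropan-2-yl)oxy]-3-(2-hydroxypropan-2-yl)-8a-methyl-1,2,3,3a,6,8a-hexahydroazulene-5-carboxylate
Product: 20 tricyclic ketal aldehyde (core 3S,3aS,6S,7S,8S,8aS; O6 and the new C7 methylene joined through C(CH3)(OCH3) as a cis-fused oxolane; formyl group on C8)
Conditions: Bu3SnH (1.3 equiv, slow addition), AIBN (0.2 equiv), CO (80 atm), PhH, 80 °C
Reagents that add atoms: carbon monoxide [C-]#[O+]
Why: In this Ueno–Stork radical cyclisation the primary radical closes 5-exo-trig onto C7 on the face of the C6 oxygen (cis-fused oxolane), and the resulting C8 radical captures CO from the opposite, less hindered face before hydrogen transfer, which sets C7 and C8 trans (radical carbonylation).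

Step 16
Reactants: 20 tricyclic ketal aldehyde
Product: 21 tricyclic ketal (E)-alkenyl iodide (core 3S,3aS,6S,7S,8R,8aS; C8 bears (E)-2-iodoethenyl)
Conditions: CrCl2 (8 equiv), CHI3 (3 equiv), THF, 0 to 23 °C
Reagents that add atoms: iodoform IC(I)I
Why: Takai olefination homologates the aldehyde to the (E)-alkenyl iodide under non-basic conditions that should not epimerise C8.

Step 17
Reactants: 21 tricyclic ketal (E)-alkenyl iodide; 22 3-methylbut-2-enoic acid
Product: 24 tert-butyl (3S,3aS,6S,7S,8S,8aR)-6-hydroxy-3-(2-hydroxypropan-2-yl)-8a-methyl-8-[(E)-2-(3-methylbut-2-enoyloxy)ethenyl]-7-(2-oxopropyl)-1,2,3,3a,6,7,8,8a-octahydroazulene-5-carboxylate, via ketal enol ester 23 (not isolated)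
Conditions: CuI (0.2 equiv), trans-N,N'-dimethylcyclohexane-1,2-diamine (0.4 equiv), Cs2CO3 (1.5 equiv), 22 (1.5 equiv), PhMe, 80 °C; then 1 M HCl, THF, 23 °C
Reagents that add atoms: water O
Why: Copper-catalysed C–O coupling of the alkenyl iodide with the carboxylate (Ullmann-type vinylation) proceeds with retention of alkene geometry to the (E)-enol ester 23, and dilute acid then hydrolyses the mixed methyl ketal to the hydroxy ketone (in equilibrium with its cyclic hemiketal).

Step 18
Reactants: 24 tert-butyl (3S,3aS,6S,7S,8S,8aR)-6-hydroxy-3-(2-hydroxypropan-2-yl)-8a-methyl-8-[(E)-2-(3-methylbut-2-enoyloxy)ethenyl]-7-(2-oxopropyl)-1,2,3,3a,6,7,8,8a-octahydroazulene-5-carboxylate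
Product: 26 (3S,3aS,6S,7S,8S,8aR)-6-hydroxy-3-(2-hydroxypropan-2-yl)-8a-methyl-8-[(E)-2-(3-methylbut-2-enoyloxy)ethenyl]-7-(2-oxopropyl)-1,2,3,3a,6,7,8,8a-octahydroazulene-5-carboxylic acid, via tris(trimethylsilyl) derivative 25 (not isolated)
Conditions: Me3SiOTf (5 equiv), 2,6-lutidine (8 equiv), CH2Cl2, 0 °C; then 10% aq. citric acid, THF, 23 °C
Reagents that add atoms: none
Why: Silyl triflate-mediated tert-butyl ester cleavage expels isobutene while silylating, and thereby protecting, the acid-sensitive tertiary carbinol; mild aqueous acid then removes all silyl groups.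

Step 19
Reactants: 26 (3S,3aS,6S,7S,8S,8aR)-6-hydroxy-3-(2-hydroxypropan-2-yl)-8a-methyl-8-[(E)-2-(3-methylbut-2-enoyloxy)ethenyl]-7-(2-oxopropyl)-1,2,3,3a,6,7,8,8a-octahydroazulene-5-carboxylic acid
Product: 27 (3S,3aS,7S,8S,8aS)-3-(2-hydroxypropan-2-yl)-8a-methyl-8-[(E)-2-(3-methylbut-2-enoyloxy)ethenyl]-6-oxo-7-(2-oxopropyl)-1,2,3,3a,6,7,8,8a-octahydroazulene-5-carboxylic acid
Conditions: Dess–Martin periodinane (1.5 equiv), NaHCO3, CH2Cl2, 0 to 23 °C
Reagents that add atoms: none
Why: Dess–Martin oxidation of the allylic C6 alcohol (through the open hydroxy ketone form) gives the enone under buffered, non-basic conditions, so that C3a (now γ to the keto acid) and the enol ester are not disturbed and C7 keeps its trans relationship to C8, which should also be the more stable one.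

Compound list
1 | 4-methyl-5,6-dihydro-2H-pyran-2-one | CC1=CC(=O)OCC1 | starting material
2 | 4-methyl-5,6-dihydro-2H-pyran-2-ol (lactol, both epimers) | CC1=CC(O)OCC1 | intermediate
3 | (3Z)-3-methylhexa-3,5-dien-1-ol | OCC/C(C)=C\C=C | intermediate
4 | tert-butyl(dimethyl){[(3Z)-3-methylhexa-3,5-dien-1-yl]oxy}silane | CC(C)(C)[Si](C)(C)OCC/C(C)=C\C=C | intermediate
5 | ethyl 3-(2-methyl-1,3-dioxolan-2-yl)propanoate | CCOC(=O)CCC1(C)OCCO1 | starting material
6 | 3-(2-methyl-1,3-dioxolan-2-yl)propanal | O=CCCC1(C)OCCO1 | intermediate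
7 | tert-butyl diazoacetate | CC(C)(C)OC(=O)C=[N+]=[N-] | starting material
8 | tert-butyl 2-diazo-3-hydroxy-5-(2-methyl-1,3-dioxolan-2-yl)pentanoate (racemic) | CC(C)(C)OC(=O)C(=[N+]=[N-])C(O)CCC1(C)OCCO1 | intermediate
9 | tert-butyl (3E)-2-diazo-5-(2-methyl-1,3-dioxolan-2-yl)pent-3-enoate | CC(C)(C)OC(=O)C(=[N+]=[N-])/C=C/CC1(C)OCCO1 | intermediate
10 | tert-butyl (1S,2S)-2-[(1Z)-4-(tert-butyldimethylsilyloxy)-2-methylbut-1-en-1-yl]-1-[(1E)-3-(2-methyl-1,3-dioxolan-2-yl)prop-1-en-1-yl]cyclopropane-1-carboxylate (cis-divinylcyclopropane) | CC(C)(C)OC(=O)[C@]1(/C=C/CC2(C)OCCO2)C[C@H]1/C=C(C)\CCO[Si](C)(C)C(C)(C)C | intermediate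
11 | tert-butyl (3R,4R)-4-[2-(tert-butyldimethylsilyloxy)ethyl]-4-methyl-3-[(2-methyl-1,3-dioxolan-2-yl)methyl]cyclohepta-1,5-diene-1-carboxylate | CC(C)(C)OC(=O)C1=C[C@@H](CC2(C)OCCO2)[C@](C)(CCO[Si](C)(C)C(C)(C)C)C=CC1 | intermediate
12 | tert-butyl (3R,4R)-4-(2-hydroxyethyl)-4-methyl-3-(2-oxopropyl)cyclohepta-1,5-diene-1-carboxylate | CC(C)(C)OC(=O)C1=C[C@@H](CC(C)=O)[C@](C)(CCO)C=CC1 | intermediate
13 | tert-butyl (3R,4R)-4-methyl-4-(2-oxoethyl)-3-(2-oxopropyl)cyclohepta-1,5-diene-1-carboxylate | CC(C)(C)OC(=O)C1=C[C@@H](CC(C)=O)[C@](C)(CC=O)C=CC1 | intermediate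
14 | tert-butyl (3aS,8aR)-3-acetyl-2-hydroxy-8a-methyl-1,2,3,3a,6,8a-hexahydroazulene-5-carboxylate (aldol adduct, C2 and C3 epimers) | CC(C)(C)OC(=O)C1=C[C@H]2C(C(C)=O)C(O)C[C@]2(C)C=CC1 | intermediate
15 | tert-butyl (3aR,8aR)-3-acetyl-8a-methyl-1,3a,6,8a-tetrahydroazulene-5-carboxylate | CC(C)(C)OC(=O)C1=C[C@H]2C(C(C)=O)=CC[C@]2(C)C=CC1 | intermediate
16 | tert-butyl (3S,3aS,8aR)-3-acetyl-8a-methyl-1,2,3,3a,6,8a-hexahydroazulene-5-carboxylate | CC(C)(C)OC(=O)C1=C[C@H]2[C@@H](C(C)=O)CC[C@]2(C)C=CC1 | intermediate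
17 | tert-butyl (3S,3aS,8aR)-3-(2-hydroxypropan-2-yl)-8a-methyl-1,2,3,3a,6,8a-hexahydroazulene-5-carboxylate | CC(C)(C)OC(=O)C1=C[C@H]2[C@@H](C(C)(C)O)CC[C@]2(C)C=CC1 | intermediate
18 | tert-butyl (3S,3aS,6S,8aR)-6-hydroxy-3-(2-hydroxypropan-2-yl)-8a-methyl-1,2,3,3a,6,8a-hexahydroazulene-5-carboxylate | CC(C)(C)OC(=O)C1=C[C@H]2[C@@H](C(C)(C)O)CC[C@]2(C)C=C[C@@H]1O | intermediate
19 | tert-butyl (3S,3aS,6S,8aR)-6-[(1-bromo-2-methoxypropan-2-yl)oxy]-3-(2-hydroxypropan-2-yl)-8a-methyl-1,2,3,3a,6,8a-hexahydroazulene-5-carboxylate (ketal epimers) | CC(C)(C)OC(=O)C1=C[C@H]2[C@@H](C(C)(C)O)CC[C@]2(C)C=C[C@@H]1OC(C)(OC)CBr | intermediate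
20 | tricyclic ketal aldehyde: tert-butyl ester with the azulene core 3S,3aS,6S,7S,8S,8aS, O6 and the C7 methylene bridged by C(CH3)(OCH3) (cis-fused 2-methoxy-2-methyloxolane, ketal epimers), formyl on C8 trans to the C7 methylene and cis to the C8a methyl | COC1(C)C[C@@H]2[C@H](O1)C(C(=O)OC(C)(C)C)=C[C@H]3[C@@H](C(C)(C)O)CC[C@]3(C)[C@H]2C=O | intermediate
21 | tricyclic ketal alkenyl iodide: as 20 with (E)-2-iodoethenyl on C8 (core 3S,3aS,6S,7S,8R,8aS) | COC1(C)C[C@@H]2[C@H](O1)C(C(=O)OC(C)(C)C)=C[C@H]3[C@@H](C(C)(C)O)CC[C@]3(C)[C@H]2/C=C/I | intermediate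
22 | 3-methylbut-2-enoic acid | CC(C)=CC(=O)O | starting material
23 | tricyclic ketal enol ester: as 20 with (E)-2-(3-methylbut-2-enoyloxy)ethenyl on C8 (core 3S,3aS,6S,7S,8S,8aR) | COC1(C)C[C@@H]2[C@H](O1)C(C(=O)OC(C)(C)C)=C[C@H]3[C@@H](C(C)(C)O)CC[C@]3(C)[C@H]2/C=C/OC(=O)C=C(C)C | intermediate
24 | tert-butyl (3S,3aS,6S,7S,8S,8aR)-6-hydroxy-3-(2-hydroxypropan-2-yl)-8a-methyl-8-[(E)-2-(3-methylbut-2-enoyloxy)ethenyl]-7-(2-oxopropyl)-1,2,3,3a,6,7,8,8a-octahydroazulene-5-carboxylate (open form of the hemiketal) | CC(=O)C[C@@H]1[C@H](O)C(C(=O)OC(C)(C)C)=C[C@H]2[C@@H](C(C)(C)O)CC[C@]2(C)[C@H]1/C=C/OC(=O)C=C(C)C | intermediate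
25 | trimethylsilyl ester of 26 carrying trimethylsilyl ethers on the C6 and tertiary hydroxyls | CC(=O)C[C@@H]1[C@H](O[Si](C)(C)C)C(C(=O)O[Si](C)(C)C)=C[C@H]2[C@@H](C(C)(C)O[Si](C)(C)C)CC[C@]2(C)[C@H]1/C=C/OC(=O)C=C(C)C | intermediate
26 | (3S,3aS,6S,7S,8S,8aR)-6-hydroxy-3-(2-hydroxypropan-2-yl)-8a-methyl-8-[(E)-2-(3-methylbut-2-enoyloxy)ethenyl]-7-(2-oxopropyl)-1,2,3,3a,6,7,8,8a-octahydroazulene-5-carboxylic acid | CC(=O)C[C@@H]1[C@H](O)C(C(=O)O)=C[C@H]2[C@@H](C(C)(C)O)CC[C@]2(C)[C@H]1/C=C/OC(=O)C=C(C)C | intermediate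
27 | (3S,3aS,7S,8S,8aS)-3-(2-hydroxypropan-2-yl)-8a-methyl-8-[(E)-2-(3-methylbut-2-enoyloxy)ethenyl]-6-oxo-7-(2-oxopropyl)-1,2,3,3a,6,7,8,8a-octahydroazulene-5-carboxylic acid | CC(=O)C[C@@H]1C(=O)C(C(=O)O)=C[C@H]2[C@@H](C(C)(C)O)CC[C@]2(C)[C@H]1/C=C/OC(=O)C=C(C)C | target

Total steps: 19. Longest linear sequence: 16 steps (steps 1–3, then 7–19; the branch through steps 4–6 is equally long).

Steps most likely to fail

Step 13 (allylic hydroxylation). The ene reaction may run on to the dienone, or oxygen may be delivered to the wrong face of C6, which would invert both C7 and C8 later. The fallback sets out from 17: exhaustive oxidation of the doubly allylic C6 methylene (t-BuOOH, catalytic Rh2(cap)4, dirhodium tetracaprolactamate, CH2Cl2) would give the cross-conjugated dienone tert-butyl (3S,3aS,8aR)-3-(2-hydroxypropan-2-yl)-8a-methyl-6-oxo-1,2,3,3a,6,8a-hexahydroazulene-5-carboxylate F1. Reagent-controlled 1,2-reduction ((R)-2-methyl-CBS-oxazaborolidine, catecholborane, PhMe, −78 °C), in which the ester-bearing alkenyl arm acts as the large group, would then return the route to 18.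

Step 17 (copper-catalysed C–O coupling). Exchange at the hindered alkenyl iodide may be slow, so that dehydroiodination or loss of the carboxylate partner competes. The fallback sets out from aldehyde 20 and omits step 16: Anders–Gaßner Wittig olefination with the ylide from [(3-methylbut-2-enoyloxy)methyl]triphenylphosphonium chloride F2 (made from chloromethyl 3-methylbut-2-enoate and PPh3; NaN(SiMe3)2, THF, −78 to 23 °C) would give enol ester 23 directly. An E/Z mixture is expected; the Z isomer would be separated or equilibrated with catalytic I2. The route is rejoined at 23, which is hydrolysed as in the second stage of step 17.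

Step 15 (radical cyclisation–carbonylation). Hydrogen transfer to the hindered C8 radical may outrun CO capture, or CO may trap the first radical before ring closure. The fallback sets out from 19 and replaces steps 15 and 16: a hydride-free radical vinyl transfer ((E)-1,2-bis(tributylstannyl)ethene in excess, AIBN, PhH, 80 °C), in which the C8 radical adds to the distannane and expels Bu3Sn•, would give the (E)-alkenylstannane F3. Iododestannylation with retention (I2, CH2Cl2, 0 °C) would return the route to 21.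

Further compounds
F1 | step 13 | tert-butyl (3S,3aS,8aR)-3-(2-hydroxypropan-2-yl)-8a-methyl-6-oxo-1,2,3,3a,6,8a-hexahydroazulene-5-carboxylate | CC(C)(C)OC(=O)C1=C[C@H]2[C@@H](C(C)(C)O)CC[C@]2(C)C=CC1=O
F2 | step 17 | [(3-methylbut-2-enoyloxy)methyl]triphenylphosphonium chloride | CC(C)=CC(=O)OC[P+](c1ccccc1)(c1ccccc1)c1ccccc1.[Cl-]
F3 | step 15 | tricyclic ketal (E)-alkenylstannane: as 20 with (E)-2-(tributylstannyl)ethenyl on C8 | COC1(C)C[C@@H]2[C@H](O1)C(C(=O)OC(C)(C)C)=C[C@H]3[C@@H](C(C)(C)O)CC[C@]3(C)[C@H]2/C=C/[Sn](CCCC)(CCCC)CCCC
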